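**Overview**

- Retrosynthesis first restores the fourteen phenols as methyl ethers, then cuts all five diaryl ether C(aryl)–O bonds at once by putting a CO back between each ether oxygen and the unflanked ring carbon it is bonded to, which turns every ether link into an aryl ester.
- The feature that allows this: each ether oxygen is bonded on one side to a ring carbon lying between two hydroxyl-bearing carbons (C1 of ring A, C4 of rings B, C, D and E) and on the other side to C1 of the next ring (B to F), the carbon para to that ring's own flanked oxygen. Oxygen at C4, oxygens at C3 and C5 and a carbon attachment site at C1 is the substitution pattern of syringic acid, so the hexamer maps onto a head-to-tail syringate oligoester lacking five CO.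
- Forward, the chain is joined as esters starting from ring F (3,4,5-trimethoxybenzoyl) and growing through rings E, D, C and B by four rounds of acylating benzyl syringate and hydrogenolysing the benzyl ester. Ring A (2,4,6-trimethoxyphenol) is attached last.
- One fivefold decarbonylation then contracts the five ester links to ether links, and BBr3 frees the phenols. No ring is formed at any stage.
- Stereochemistry: the target is achiral, with no stereocentre and no stereogenic double bond, so nothing has to be set.

Key step: step 12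

Notation used in the names: TMB = 3,4,5-trimethoxybenzoyl (ring F). Syr = the syringoyl unit –O–C6H2(OMe)2–C(=O)– (oxygen at C4, methoxy groups at C3 and C5, carbonyl at C1), acylated on its 4-oxygen by the unit written to its left and carrying on its carbonyl the group written to its right. Remark on the chemistry: methyl is kept as the only protecting group for all fourteen phenolic oxygens, because it survives hydrogenolysis, acid chloride formation and hot zerovalent nickel and is removed in one operation at the end.

**Route**

Step 1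
Reactants: 1 syringic acid
Product: 2 benzyl syringate
Conditions: BnBr, KHCO3, DMF, 40 °C
Reagents that add atoms: benzyl bromide, BrCc1ccccc1
Why: Chemoselective SN2 O-alkylation of the carboxylate, since bicarbonate deprotonates only the carboxylic acid and leaves the much less acidic, doubly ortho-substituted phenol free.

Step 2
Reactants: 2 benzyl syringate; 3 3,4,5-trimethoxybenzoyl chloride
Product: 4 two-ring benzyl ester TMB–Syr–OBn
Conditions: Et3N, DMAP (cat.), CH2Cl2, 0 °C → rt
Reagents that add atoms: none
Why: DMAP-catalysed O-acylation through the N-acylpyridinium ion overcomes the shielding of the phenol by its two ortho methoxy groups, and the benzyl ester is inert to these conditions.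

Step 3
Reactants: 4 two-ring benzyl ester TMB–Syr–OBn
Product: 5 two-ring acid TMB–Syr–OH
Conditions: H2 (1 atm), Pd/C (10% Pd on carbon), THF/EtOAc, rt
Reagents that add atoms: none
Why: Heterogeneous hydrogenolysis cleaves only the benzylic C–O bond, so the aryl ester link and the methyl ethers should be untouched.

Step 4
Reactants: 5 two-ring acid TMB–Syr–OH; 2 benzyl syringate
Product: 7 three-ring benzyl ester TMB–Syr2–OBn, via two-ring acid chloride 6 (not isolated)
Conditions: (COCl)2, DMF (cat.), CH2Cl2, 0 °C → rt, evaporate; then 2, Et3N, DMAP (cat.), CH2Cl2, 0 °C → rt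
Reagents that add atoms: oxalyl chloride, O=C(Cl)C(=O)Cl (supplies the chlorine of intermediate 6 only; no atom of it remains in 7)
Why: Acid chloride formation under chloroiminium (Vilsmeier-type) catalysis followed by DMAP-catalysed esterification; the acid chloride is far more electrophilic than the aryl ester already in the chain, so the phenol of 2 should be acylated without acyl exchange.

Step 5
Reactants: 7 three-ring benzyl ester TMB–Syr2–OBn
Product: 8 three-ring acid TMB–Syr2–OH
Conditions: H2 (1 atm), Pd/C (10% Pd on carbon), THF/EtOAc, rt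
Reagents that add atoms: none
Why: Benzyl ester hydrogenolysis as in step 3; the two aryl ester links carry no benzylic C–O bond and should remain.

Step 6
Reactants: 8 three-ring acid TMB–Syr2–OH; 2 benzyl syringate
Product: 10 four-ring benzyl ester TMB–Syr3–OBn, via three-ring acid chloride 9 (not isolated)
Conditions: (COCl)2, DMF (cat.), CH2Cl2, 0 °C → rt, evaporate; then 2, Et3N, DMAP (cat.), CH2Cl2, 0 °C → rt
Reagents that add atoms: oxalyl chloride, O=C(Cl)C(=O)Cl (supplies the chlorine of intermediate 9 only; no atom of it remains in 10)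
Why: The same acid chloride esterification as in step 4, which adds ring C as one more syringoyl unit.

Step 7
Reactants: 10 four-ring benzyl ester TMB–Syr3–OBn
Product: 11 four-ring acid TMB–Syr3–OH
Conditions: H2 (1 atm), Pd/C (10% Pd on carbon), THF, rt
Reagents that add atoms: none
Why: Benzyl ester hydrogenolysis as before, run in THF to keep the longer oligoester in solution.

Step 8
Reactants: 11 four-ring acid TMB–Syr3–OH; 2 benzyl syringate
Product: 13 five-ring benzyl ester TMB–Syr4–OBn, via four-ring acid chloride 12 (not isolated)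
Conditions: (COCl)2, DMF (cat.), CH2Cl2, 0 °C → rt, evaporate; then 2, Et3N, DMAP (cat.), CH2Cl2, 0 °C → rt
Reagents that add atoms: oxalyl chloride, O=C(Cl)C(=O)Cl (supplies the chlorine of intermediate 12 only; no atom of it remains in 13)
Why: The same acid chloride esterification, which adds ring B; short reaction time at low temperature should keep the free aryloxide from attacking the internal ester links.

Step 9
Reactants: 13 five-ring benzyl ester TMB–Syr4–OBn
Product: 14 five-ring acid TMB–Syr4–OH
Conditions: H2 (1 atm), Pd/C (10% Pd on carbon), THF, rt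
Reagents that add atoms: none
Why: Benzyl ester hydrogenolysis as before; the four aryl ester links and ten methyl ethers should not be affected.

Step 10
Reactants: 15 2,4,6-trimethoxybenzaldehyde
Product: 17 2,4,6-trimethoxyphenol, via 2,4,6-trimethoxyphenyl formate 16 (not isolated)
Conditions: mCPBA, CH2Cl2, 0 °C → rt; aq. NaHCO3/Na2S2O3 wash, evaporate; then K2CO3 (cat.), MeOH, rt, argon
Reagents that add atoms: meta-chloroperbenzoic acid, O=C(OO)c1cccc(Cl)c1
Why: Baeyer–Villiger (Dakin-type) oxidation, in which the very electron-rich aryl group migrates in preference to hydrogen to give the aryl formate, followed by mild methanolysis of the formate to the phenol.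

Step 11
Reactants: 14 five-ring acid TMB–Syr4–OH; 17 2,4,6-trimethoxyphenol
Product: 19 hexa-aryl pentaester TMB–Syr4–O-(2,4,6-trimethoxyphenyl), via five-ring acid chloride 18 (not isolated)
Conditions: (COCl)2, DMF (cat.), CH2Cl2, 0 °C → rt, evaporate; then 17, Et3N, DMAP (cat.), CH2Cl2, 0 °C → rt, argon
Reagents that add atoms: oxalyl chloride, O=C(Cl)C(=O)Cl (supplies the chlorine of intermediate 18 only; no atom of it remains in 19)
Why: Acid chloride esterification with DMAP catalysis; 17 has no para acyl group and is a better nucleophile than 2, so acylation of this hindered phenol should be at least as easy as in the earlier rounds, and argon protects it from oxidation.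

Step 12
Reactants: 19 hexa-aryl pentaester TMB–Syr4–O-(2,4,6-trimethoxyphenyl)
Product: 20 tetradeca-O-methyl hexaphenyl pentaether
Conditions: Ni(cod)2 (10 mol% per ester link), dcypt [3,4-bis(dicyclohexylphosphino)thiophene] (20 mol% per link), K3PO4, m-xylene, 160 °C, slow argon sweep
Reagents that add atoms: none
Why: Proposed new method: at each of the five ester links zerovalent nickel carrying the bulky, electron-rich diphosphine should insert into the C(acyl)–O bond, the aroyl ligand should lose CO by migration and dissociation (made irreversible by the argon sweep), and C(aryl)–O reductive elimination from the resulting aryl nickel aryloxide should give the diaryl ether and regenerate zerovalent nickel. The closest known reaction type is the nickel- or palladium-catalysed decarbonylative diaryl ether synthesis from aryl esters of aromatic acids, which is established for single ester links of azine carboxylates but not for five electron-rich benzoate links in one molecule. No ring closes and no stereocentre is created; the five bonds (C1 of rings F, E, D, C and B to the flanked oxygen of the neighbouring ring) form independently, so partly decarbonylated material can re-enter the cycle. The step needs insertion into C(acyl)–O rather than C(aryl)–O or C–OMe, and it needs each aryloxide to stay on the nickel that cleaved it; the two methoxy groups ortho to every ester oxygen shield the aryl–oxygen bond and can chelate the aryloxide to nickel until it is eliminated. Four of the five leaving aryloxides carry a para acyl group when first cleaved, which weakens the ester C–O bond, and every aryl carbon on nickel lacks ortho substituents and is meta to two inductively withdrawing methoxy groups, which should help the difficult C–O reductive elimination.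

Step 13
Reactants: 20 tetradeca-O-methyl hexaphenyl pentaether
Product: 21 target CNP0187343.0
Conditions: BBr3 (excess), CH2Cl2, −78 °C → rt, argon; then degassed H2O/MeOH, 0 °C
Reagents that add atoms: none
Why: Lewis acid demethylation, in which BBr3 binds each methoxy oxygen and bromide attacks the methyl carbon (SN2); the diaryl ether oxygens carry only sp2 carbons and cannot be cleaved this way, and hydrolysis of the aryl borates on quench should free all fourteen phenols.

**Compound list**

1 | syringic acid (4-hydroxy-3,5-dimethoxybenzoic acid) | COc1cc(C(=O)O)cc(OC)c1O | starting material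
2 | benzyl syringate (benzyl 4-hydroxy-3,5-dimethoxybenzoate) | COc1cc(C(=O)OCc2ccccc2)cc(OC)c1O | intermediate
3 | 3,4,5-trimethoxybenzoyl chloride | COc1cc(C(Cl)=O)cc(OC)c1OC | starting material
4 | two-ring benzyl ester TMB–Syr–OBn (benzyl 3,5-dimethoxy-4-(3,4,5-trimethoxybenzoyloxy)benzoate) | COc1cc(C(=O)Oc2c(OC)cc(C(=O)OCc3ccccc3)cc2OC)cc(OC)c1OC | intermediate
5 | two-ring acid TMB–Syr–OH (3,5-dimethoxy-4-(3,4,5-trimethoxybenzoyloxy)benzoic acid) | COc1cc(C(=O)Oc2c(OC)cc(C(=O)O)cc2OC)cc(OC)c1OC | intermediate
6 | two-ring acid chloride TMB–Syr–Cl | COc1cc(C(=O)Oc2c(OC)cc(C(Cl)=O)cc2OC)cc(OC)c1OC | intermediate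
7 | three-ring benzyl ester TMB–Syr2–OBn | COc1cc(C(=O)Oc2c(OC)cc(C(=O)Oc3c(OC)cc(C(=O)OCc4ccccc4)cc3OC)cc2OC)cc(OC)c1OC | intermediate
8 | three-ring acid TMB–Syr2–OH | COc1cc(C(=O)Oc2c(OC)cc(C(=O)Oc3c(OC)cc(C(=O)O)cc3OC)cc2OC)cc(OC)c1OC | intermediate
9 | three-ring acid chloride TMB–Syr2–Cl | COc1cc(C(=O)Oc2c(OC)cc(C(=O)Oc3c(OC)cc(C(Cl)=O)cc3OC)cc2OC)cc(OC)c1OC | intermediate
10 | four-ring benzyl ester TMB–Syr3–OBn | COc1cc(C(=O)Oc2c(OC)cc(C(=O)Oc3c(OC)cc(C(=O)Oc4c(OC)cc(C(=O)OCc5ccccc5)cc4OC)cc3OC)cc2OC)cc(OC)c1OC | intermediate
11 | four-ring acid TMB–Syr3–OH | COc1cc(C(=O)Oc2c(OC)cc(C(=O)Oc3c(OC)cc(C(=O)Oc4c(OC)cc(C(=O)O)cc4OC)cc3OC)cc2OC)cc(OC)c1OC | intermediate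
12 | four-ring acid chloride TMB–Syr3–Cl | COc1cc(C(=O)Oc2c(OC)cc(C(=O)Oc3c(OC)cc(C(=O)Oc4c(OC)cc(C(Cl)=O)cc4OC)cc3OC)cc2OC)cc(OC)c1OC | intermediate
13 | five-ring benzyl ester TMB–Syr4–OBn | COc1cc(C(=O)Oc2c(OC)cc(C(=O)Oc3c(OC)cc(C(=O)Oc4c(OC)cc(C(=O)Oc5c(OC)cc(C(=O)OCc6ccccc6)cc5OC)cc4OC)cc3OC)cc2OC)cc(OC)c1OC | intermediate
14 | five-ring acid TMB–Syr4–OH | COc1cc(C(=O)Oc2c(OC)cc(C(=O)Oc3c(OC)cc(C(=O)Oc4c(OC)cc(C(=O)Oc5c(OC)cc(C(=O)O)cc5OC)cc4OC)cc3OC)cc2OC)cc(OC)c1OC | intermediate
15 | 2,4,6-trimethoxybenzaldehyde | COc1cc(OC)c(C=O)c(OC)c1 | starting material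
16 | 2,4,6-trimethoxyphenyl formate | COc1cc(OC)c(OC=O)c(OC)c1 | intermediate
17 | 2,4,6-trimethoxyphenol (ring A) | COc1cc(OC)c(O)c(OC)c1 | intermediate
18 | five-ring acid chloride TMB–Syr4–Cl | COc1cc(C(=O)Oc2c(OC)cc(C(=O)Oc3c(OC)cc(C(=O)Oc4c(OC)cc(C(=O)Oc5c(OC)cc(C(Cl)=O)cc5OC)cc4OC)cc3OC)cc2OC)cc(OC)c1OC | intermediate
19 | hexa-aryl pentaester TMB–Syr4–O-(2,4,6-trimethoxyphenyl) | COc1cc(C(=O)Oc2c(OC)cc(C(=O)Oc3c(OC)cc(C(=O)Oc4c(OC)cc(C(=O)Oc5c(OC)cc(C(=O)Oc6c(OC)cc(OC)cc6OC)cc5OC)cc4OC)cc3OC)cc2OC)cc(OC)c1OC | intermediate
20 | tetradeca-O-methyl hexaphenyl pentaether (every C(=O)–O link of 19 replaced by an ether oxygen) | COc1cc(Oc2c(OC)cc(Oc3c(OC)cc(Oc4c(OC)cc(Oc5c(OC)cc(Oc6c(OC)cc(OC)cc6OC)cc5OC)cc4OC)cc3OC)cc2OC)cc(OC)c1OC | intermediate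
21 | CNP0187343.0 (tetradecahydroxy hexaphenyl pentaether) | Oc1cc(O)c(Oc2cc(O)c(Oc3cc(O)c(Oc4cc(O)c(Oc5cc(O)c(Oc6cc(O)c(O)c(O)c6)c(O)c5)c(O)c4)c(O)c3)c(O)c2)c(O)c1 | target

**Count and risks**

Total step count: 13. Longest linear sequence: 12 steps (steps 1 to 9, then 11, 12 and 13; step 10 is the side branch to ring A).

Steps most likely to fail:

1. Step 12. What may go wrong: the decarbonylation stalls after only some of the links have reacted, insertion fails at the electron-rich ester to ring A, CO stays bound to nickel, or aryloxides exchange between chains and cut or shuffle the oligomer. The fallback uses known copper chemistry, sets out from 17 and comes back to the route at 20. Purchased 4-bromo-2,6-dimethoxyphenol is benzylated (BnBr, K2CO3, DMF) to 2-(benzyloxy)-5-bromo-1,3-dimethoxybenzene F1. Ullmann-type coupling of 17 with F1 (CuI, picolinic acid, K3PO4, DMSO, 100 °C) should give 2-[4-(benzyloxy)-3,5-dimethoxyphenoxy]-1,3,5-trimethoxybenzene F2, and hydrogenolysis (H2, Pd/C) should give 2,6-dimethoxy-4-(2,4,6-trimethoxyphenoxy)phenol F3. Repeating the same coupling with F1 and the same hydrogenolysis three more times should give in turn the three-ring benzyl ether F4, the three-ring phenol F5, the four-ring benzyl ether F6, the four-ring phenol F7, the five-ring benzyl ether F8 and the five-ring phenol F9. A last coupling of F9 with purchased 5-bromo-1,2,3-trimethoxybenzene under the same copper conditions should give 20.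

2. Step 13. What may go wrong: cleavage of the fourteen methyl ethers stays incomplete, and the very electron-rich polyphenol is oxidised by air during isolation. The fallback changes how the target is released, sets out from 20 and comes back at 21. After the BBr3 treatment and quench the crude polyphenol is not purified but acetylated directly (Ac2O, pyridine, DMAP cat.) to the tetradecaacetate of the target F10, which is stable to air and silica, so that under-demethylated material can be separated and resubmitted. Acid-catalysed methanolysis of F10 (HCl generated from AcCl in degassed MeOH, rt, argon), with only volatile methyl acetate as the other product, should then give 21 without exposing a phenoxide to air.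

3. Step 11. What may go wrong: acylation of the doubly ortho-substituted, easily oxidised phenol by the largest and least soluble acid chloride is slow, so that oxidation of the phenol and acyl exchange along the chain by free aryloxide compete. The fallback attaches ring A to a monomer instead, sets out from 17 and 11, and comes back at 19 (steps 8 and 9 are then not needed). Purchased 4-(benzyloxy)-3,5-dimethoxybenzoic acid is converted with (COCl)2 and catalytic DMF into 4-(benzyloxy)-3,5-dimethoxybenzoyl chloride F11, which is used in excess to acylate 17 (Et3N, DMAP, CH2Cl2) and should give 2,4,6-trimethoxyphenyl 4-(benzyloxy)-3,5-dimethoxybenzoate F12. Hydrogenolysis of the benzyl ether (H2, Pd/C) should give 2,4,6-trimethoxyphenyl 4-hydroxy-3,5-dimethoxybenzoate F13, a phenol of the same kind as 2. The four-ring acid chloride 12, generated from 11 as in step 8, then acylates F13 (Et3N, DMAP, CH2Cl2) to give 19.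

**Further compounds**

F1 | step 12 | 2-(benzyloxy)-5-bromo-1,3-dimethoxybenzene | COc1cc(Br)cc(OC)c1OCc1ccccc1
F2 | step 12 | 2-[4-(benzyloxy)-3,5-dimethoxyphenoxy]-1,3,5-trimethoxybenzene (two-ring benzyl ether, rings A and B) | COc1cc(OC)c(Oc2cc(OC)c(OCc3ccccc3)c(OC)c2)c(OC)c1
F3 | step 12 | 2,6-dimethoxy-4-(2,4,6-trimethoxyphenoxy)phenol (two-ring phenol) | COc1cc(OC)c(Oc2cc(OC)c(O)c(OC)c2)c(OC)c1
F4 | step 12 | three-ring benzyl ether (rings A, B, C; benzyloxy at C4 of ring C) | COc1cc(OC)c(Oc2cc(OC)c(Oc3cc(OC)c(OCc4ccccc4)c(OC)c3)c(OC)c2)c(OC)c1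
F5 | step 12 | three-ring phenol (rings A, B, C; hydroxyl at C4 of ring C) | COc1cc(OC)c(Oc2cc(OC)c(Oc3cc(OC)c(O)c(OC)c3)c(OC)c2)c(OC)c1
F6 | step 12 | four-ring benzyl ether (rings A to D; benzyloxy at C4 of ring D) | COc1cc(OC)c(Oc2cc(OC)c(Oc3cc(OC)c(Oc4cc(OC)c(OCc5ccccc5)c(OC)c4)c(OC)c3)c(OC)c2)c(OC)c1
F7 | step 12 | four-ring phenol (rings A to D; hydroxyl at C4 of ring D) | COc1cc(OC)c(Oc2cc(OC)c(Oc3cc(OC)c(Oc4cc(OC)c(O)c(OC)c4)c(OC)c3)c(OC)c2)c(OC)c1
F8 | step 12 | five-ring benzyl ether (rings A to E; benzyloxy at C4 of ring E) | COc1cc(OC)c(Oc2cc(OC)c(Oc3cc(OC)c(Oc4cc(OC)c(Oc5cc(OC)c(OCc6ccccc6)c(OC)c5)c(OC)c4)c(OC)c3)c(OC)c2)c(OC)c1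
F9 | step 12 | five-ring phenol (rings A to E; hydroxyl at C4 of ring E) | COc1cc(OC)c(Oc2cc(OC)c(Oc3cc(OC)c(Oc4cc(OC)c(Oc5cc(OC)c(O)c(OC)c5)c(OC)c4)c(OC)c3)c(OC)c2)c(OC)c1
F10 | step 13 | tetradecaacetate of the target | CC(=O)Oc1cc(OC(C)=O)c(Oc2cc(OC(C)=O)c(Oc3cc(OC(C)=O)c(Oc4cc(OC(C)=O)c(Oc5cc(OC(C)=O)c(Oc6cc(OC(C)=O)c(OC(C)=O)c(OC(C)=O)c6)c(OC(C)=O)c5)c(OC(C)=O)c4)c(OC(C)=O)c3)c(OC(C)=O)c2)c(OC(C)=O)c1
F11 | step 11 | 4-(benzyloxy)-3,5-dimethoxybenzoyl chloride | COc1cc(C(Cl)=O)cc(OC)c1OCc1ccccc1
F12 | step 11 | 2,4,6-trimethoxyphenyl 4-(benzyloxy)-3,5-dimethoxybenzoate | COc1cc(OC)c(OC(=O)c2cc(OC)c(OCc3ccccc3)c(OC)c2)c(OC)c1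
F13 | step 11 | 2,4,6-trimethoxyphenyl 4-hydroxy-3,5-dimethoxybenzoate | COc1cc(OC)c(OC(=O)c2cc(OC)c(O)c(OC)c2)c(OC)c1
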